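**Plan**
The target is 6,8''-bigenistein. Unit 1 is the isoflavone joined at C6 (its benzo ring is ring A), unit 2 the isoflavone joined at C8'' (its benzo ring is ring B). Six methyl ethers mask the phenols to the end.
Cuts: in unit 2, C4''–C4a'' (acylation) and C2''–C3'' plus O1''–C2'' (amide acetal carbon); in unit 1, O1–C8a and C4–C4a (aryne annulation) and C2–C3 (formylation of an arylacetate); the C6–C8'' biaryl bond (Negishi coupling of two pieces of 3,5-dimethoxyphenol).
Forward order: biaryl, then ring A made into an ortho-silylaryl triflate, then the pyranone of unit 1 on the aryne, then the pyranone of unit 2 by the deoxybenzoin route, then sixfold demethylation.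
Enabling feature: in unit 1 the neighbouring carbons C8a and C4a carry O1 and C4, and the C5 oxygen next to C4a polarises an aryne across C4a–C8a so that oxygen enters at C8a and the acyl carbon at C4a.
Stereochemistry: there is no stereocentre; the biaryl axis is formed without control.

Key step: step 9

Assumption: the SMILES carries no axial descriptor although the C6–C8'' axis has four ortho oxygens and may be configurationally stable, so the axis is left uncontrolled and the material is taken as the racemate (from step 6 onward).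

**Route**

Step 1
Reactants: 1 3,5-dimethoxyphenol
Product: 2 1,3-dimethoxy-5-(methoxymethoxy)benzene
Conditions: NaH, MOMCl, THF/DMF, 0 °C to rt
Reagents that add atoms: chloromethyl methyl ether, COCCl
Why: Williamson-type O-alkylation of the sodium phenoxide by the reactive α-chloro ether gives the MOM acetal, which is stable to organolithiums, fluoride and palladium and serves as the ortho-director in the next step.

Step 2
Reactants: 2 1,3-dimethoxy-5-(methoxymethoxy)benzene
Product: 4 2-iodo-1,5-dimethoxy-3-(methoxymethoxy)benzene, via aryllithium 3 (not isolated)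
Conditions: n-BuLi, TMEDA, THF, 0 °C; then I2, −78 °C to rt
Reagents that add atoms: iodine, II
Why: Directed ortho-metalation, in which the chelating OMOM group outranks methoxy, so lithiation should occur at one of the two equivalent carbons flanked by OMOM and OMe and iodine traps the aryllithium (an isomer iodinated between the two methoxy groups, if formed, would be separated here).

Step 3
Reactants: 1 3,5-dimethoxyphenol
Product: 5 (3,5-dimethoxyphenoxy)tri(propan-2-yl)silane
Conditions: NaH, TIPSCl, THF, 0 °C to rt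
Reagents that add atoms: chlorotri(propan-2-yl)silane, CC(C)[Si](Cl)(C(C)C)C(C)C
Why: O-silylation of the phenoxide gives a bulky silyl ether that is a poor director and shields its own ortho positions in the following lithiation.

Step 4
Reactants: 5 (3,5-dimethoxyphenoxy)tri(propan-2-yl)silane; 4 2-iodo-1,5-dimethoxy-3-(methoxymethoxy)benzene
Product: 8 {[2,2',4',6-tetramethoxy-6'-(methoxymethoxy)biphenyl-4-yl]oxy}tri(propan-2-yl)silane, via aryllithium 6 (not isolated), via arylzinc chloride 7 (not isolated)
Conditions: n-BuLi, THF, 0 °C to rt; ZnCl2, THF, 0 °C to rt; then 4, Pd2(dba)3 (2 mol %), RuPhos (8 mol %), THF, 70 °C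
Reagents that add atoms: none
Why: Directed ortho-metalation between the two methoxy groups, transmetalation to zinc and Negishi coupling under a zerovalent palladium catalyst with the bulky dialkylbiarylphosphine RuPhos, a combination suited to tetra-ortho-substituted biaryls, while the arylzinc avoids the protodeboronation typical of 2,6-dialkoxyarylboronic acids.

Step 5
Reactants: 8 {[2,2',4',6-tetramethoxy-6'-(methoxymethoxy)biphenyl-4-yl]oxy}tri(propan-2-yl)silane
Product: 9 2,2',4',6-tetramethoxy-6'-(methoxymethoxy)biphenyl-4-ol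
Conditions: TBAF, AcOH, THF, 0 °C
Reagents that add atoms: none
Why: Fluoride-induced desilylation of the aryl silyl ether, buffered with acetic acid so that the phenoxide is protonated at once, leaves the acetal and methyl ethers untouched.

Step 6
Reactants: 9 2,2',4',6-tetramethoxy-6'-(methoxymethoxy)biphenyl-4-ol
Product: 10 3-bromo-2,2',4',6-tetramethoxy-6'-(methoxymethoxy)biphenyl-4-ol
Conditions: NBS (1.0 equiv), CH2Cl2, −78 to −20 °C
Reagents that add atoms: N-bromosuccinimide, O=C1CCC(=O)N1Br
Why: Electrophilic aromatic bromination, in which the free hydroxyl activates ring A more strongly than any ether activates ring B, the para position is blocked and the two ortho positions are equivalent, so one equivalent of NBS at low temperature should give a single ortho-bromophenol.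

Step 7
Reactants: 10 3-bromo-2,2',4',6-tetramethoxy-6'-(methoxymethoxy)biphenyl-4-ol
Product: 14 2,2',4',6-tetramethoxy-6'-(methoxymethoxy)-3-(trimethylsilyl)biphenyl-4-yl trifluoromethanesulfonate, via silyl ether 11 (not isolated), via aryllithium 12 (not isolated), via lithium phenoxide 13 (not isolated)
Conditions: HMDS, THF, 70 °C, then evaporate; n-BuLi, THF, −78 °C; then Tf2O, −78 to −40 °C
Reagents that add atoms: hexamethyldisilazane, C[Si](C)(C)N[Si](C)(C)C; trifluoromethanesulfonic anhydride, O=S(=O)(OS(=O)(=O)C(F)(F)F)C(F)(F)F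
Why: O-silylation, bromine–lithium exchange and retro-Brook 1,3-shift of silicon from oxygen to carbon give the ortho-silyl phenoxide, which is trapped as the triflate in the standard preparation of ortho-silylaryl triflates, and halogen–metal exchange at −78 °C outpaces any deprotonation next to the ring-B ethers.

Step 8
Reactants: 15 methyl (4-methoxyphenyl)acetate; 16 methyl formate
Product: 17 methyl (2Z)-3-hydroxy-2-(4-methoxyphenyl)prop-2-enoate
Conditions: NaH, THF, 0 °C to rt; then 1 M HCl
Reagents that add atoms: none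
Why: Crossed Claisen condensation of the ester enolate with non-enolisable methyl formate is driven by formation of the stabilised sodium enolate, and acidification gives the hydrogen-bonded Z enol.

Step 9
Reactants: 14 2,2',4',6-tetramethoxy-6'-(methoxymethoxy)-3-(trimethylsilyl)biphenyl-4-yl trifluoromethanesulfonate; 17 methyl (2Z)-3-hydroxy-2-(4-methoxyphenyl)prop-2-enoate
Product: 19 6-[2,4-dimethoxy-6-(methoxymethoxy)phenyl]-5,7-dimethoxy-3-(4-methoxyphenyl)-4H-chromen-4-one, via aryne 18 (not isolated)
Conditions: CsF (4 equiv), THF, 65 °C, slow addition of 14 to 17 (1.5 equiv)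
Reagents that add atoms: none
Why: Proposed new method: fluoride removes the trimethylsilyl group of 14 and triflate departs to give aryne 18, the caesium enolate of 17 adds through its formyl oxygen to C8a, and the aryl anion that results at C4a adds to the cis-disposed methyl ester and expels methoxide, so that O1–C8a and C4–C4a are made in one operation. The closest known reaction type is the fluoride-triggered annulation of arynes by salicylate esters to xanthones, with the insertion of arynes into the C–O bond of carboxylic acids (to ortho-hydroxyaryl ketones) as a second relative; what is new is an enol oxygen in place of a phenol oxygen. The pyranone of unit 1 closes by a 6-exo-trig acyl substitution and no stereocentre is formed. Three selectivities are needed: the orientation on the aryne, O- instead of C-arylation of the ambident enolate, and ring closure ahead of protonation of the aryl anion. The orientation follows from the C5 methoxy group, which distorts the aryne so that the nucleophile enters at the remote carbon C8a and the charge develops next to the methoxy group; O-arylation is expected because enolates of this α-aryl hydroxymethylene ester type are known to be alkylated at oxygen and C-attack would have to build a quaternary carbon carrying two aryl groups. THF in place of acetonitrile removes the obvious proton source, and the caesium-chelated Z enolate, in which the enolate oxygen and the ester are cis, places the ester within reach of C4a.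

Step 10
Reactants: 19 6-[2,4-dimethoxy-6-(methoxymethoxy)phenyl]-5,7-dimethoxy-3-(4-methoxyphenyl)-4H-chromen-4-one
Product: 20 6-(2-hydroxy-4,6-dimethoxyphenyl)-5,7-dimethoxy-3-(4-methoxyphenyl)-4H-chromen-4-one
Conditions: HCl (cat.), MeOH/THF, 50 °C
Reagents that add atoms: none
Why: Acid-catalysed acetal exchange with methanol removes the MOM group as dimethoxymethane, while aryl methyl ethers and the isoflavone are stable to methanolic HCl.

Step 11
Reactants: 20 6-(2-hydroxy-4,6-dimethoxyphenyl)-5,7-dimethoxy-3-(4-methoxyphenyl)-4H-chromen-4-one; 21 (4-methoxyphenyl)acetic acid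
Product: 22 6-{2-hydroxy-4,6-dimethoxy-3-[(4-methoxyphenyl)acetyl]phenyl}-5,7-dimethoxy-3-(4-methoxyphenyl)-4H-chromen-4-one
Conditions: BF3·OEt2 (solvent), 85 °C; then aq NaOAc
Reagents that add atoms: none
Why: Friedel–Crafts acylation by way of O-acylation and Fries shift in BF3·OEt2, the standard deoxybenzoin synthesis, should place the acyl group ortho to the hydroxyl, where the boron-chelated hydroxy ketone is the stable product, because the only other free carbon of ring B lies between two methoxy groups and C8 of unit 1 belongs to a ring deactivated by the Lewis-acid-complexed pyranone.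

Step 12
Reactants: 22 6-{2-hydroxy-4,6-dimethoxy-3-[(4-methoxyphenyl)acetyl]phenyl}-5,7-dimethoxy-3-(4-methoxyphenyl)-4H-chromen-4-one
Product: 24 5,5',7,7'-tetramethoxy-3,3'-bis(4-methoxyphenyl)-4H,4'H-[6,8'-bichromene]-4,4'-dione (6,8''-bigenistein hexamethyl ether), via enaminone 23 (not isolated)
Conditions: Me2NCH(OMe)2 (3 equiv), toluene, 100 °C
Reagents that add atoms: N,N-dimethylformamide dimethyl acetal, COC(OC)N(C)C
Why: Condensation of the activated methylene with the amide acetal gives enaminone 23, and conjugate addition of the neighbouring phenol with loss of dimethylamine closes the second pyranone (standard deoxybenzoin route to isoflavones).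

Step 13
Reactants: 24 5,5',7,7'-tetramethoxy-3,3'-bis(4-methoxyphenyl)-4H,4'H-[6,8'-bichromene]-4,4'-dione (6,8''-bigenistein hexamethyl ether)
Product: 25 5,5',7,7'-tetrahydroxy-3,3'-bis(4-hydroxyphenyl)-4H,4'H-[6,8'-bichromene]-4,4'-dione (6,8''-bigenistein, CNP0184660.0)
Conditions: BBr3 (15 equiv), CH2Cl2, −78 to 40 °C; then MeOH, H2O
Reagents that add atoms: none
Why: Lewis-acid cleavage of the six aryl methyl ethers by BBr3 (the carbonyl-chelated 5-ethers first, the others on warming with excess reagent) should succeed because the isoflavone nucleus is stable to acid and no other functional group is present.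

**Compound list**
1 | 3,5-dimethoxyphenol | COc1cc(O)cc(OC)c1 | starting material
2 | 1,3-dimethoxy-5-(methoxymethoxy)benzene | COCOc1cc(OC)cc(OC)c1 | intermediate
3 | [2,4-dimethoxy-6-(methoxymethoxy)phenyl]lithium (formed in the flask) | [Li]c1c(OC)cc(OC)cc1OCOC | intermediate
4 | 2-iodo-1,5-dimethoxy-3-(methoxymethoxy)benzene | COCOc1cc(OC)cc(OC)c1I | intermediate
5 | (3,5-dimethoxyphenoxy)tri(propan-2-yl)silane | COc1cc(O[Si](C(C)C)(C(C)C)C(C)C)cc(OC)c1 | intermediate
6 | (2,6-dimethoxy-4-{[tri(propan-2-yl)silyl]oxy}phenyl)lithium (formed in the flask) | COc1cc(O[Si](C(C)C)(C(C)C)C(C)C)cc(OC)c1[Li] | intermediate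
7 | chloro(2,6-dimethoxy-4-{[tri(propan-2-yl)silyl]oxy}phenyl)zinc (formed in the flask) | COc1cc(O[Si](C(C)C)(C(C)C)C(C)C)cc(OC)c1[Zn]Cl | intermediate
8 | {[2,2',4',6-tetramethoxy-6'-(methoxymethoxy)biphenyl-4-yl]oxy}tri(propan-2-yl)silane | COCOc1cc(OC)cc(OC)c1-c1c(OC)cc(O[Si](C(C)C)(C(C)C)C(C)C)cc1OC | intermediate
9 | 2,2',4',6-tetramethoxy-6'-(methoxymethoxy)biphenyl-4-ol | COCOc1cc(OC)cc(OC)c1-c1c(OC)cc(O)cc1OC | intermediate
10 | 3-bromo-2,2',4',6-tetramethoxy-6'-(methoxymethoxy)biphenyl-4-ol (racemic axis) | COCOc1cc(OC)cc(OC)c1-c1c(OC)cc(O)c(Br)c1OC | intermediate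
11 | {[3-bromo-2,2',4',6-tetramethoxy-6'-(methoxymethoxy)biphenyl-4-yl]oxy}(trimethyl)silane (formed in the flask) | COCOc1cc(OC)cc(OC)c1-c1c(OC)cc(O[Si](C)(C)C)c(Br)c1OC | intermediate
12 | {2,2',4',6-tetramethoxy-6'-(methoxymethoxy)-4-[(trimethylsilyl)oxy]biphenyl-3-yl}lithium (formed in the flask) | COCOc1cc(OC)cc(OC)c1-c1c(OC)cc(O[Si](C)(C)C)c([Li])c1OC | intermediate
13 | lithium 2,2',4',6-tetramethoxy-6'-(methoxymethoxy)-3-(trimethylsilyl)biphenyl-4-olate (formed in the flask) | COCOc1cc(OC)cc(OC)c1-c1c(OC)cc([O-])c([Si](C)(C)C)c1OC.[Li+] | intermediate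
14 | 2,2',4',6-tetramethoxy-6'-(methoxymethoxy)-3-(trimethylsilyl)biphenyl-4-yl trifluoromethanesulfonate | COCOc1cc(OC)cc(OC)c1-c1c(OC)cc(OS(=O)(=O)C(F)(F)F)c([Si](C)(C)C)c1OC | intermediate
15 | methyl (4-methoxyphenyl)acetate | COC(=O)Cc1ccc(OC)cc1 | starting material
16 | methyl formate | COC=O | starting material
17 | methyl (2Z)-3-hydroxy-2-(4-methoxyphenyl)prop-2-enoate | O/C=C(\C(=O)OC)c1ccc(OC)cc1 | intermediate
18 | 3,4-didehydro-2,2',4',6-tetramethoxy-6'-(methoxymethoxy)biphenyl (aryne, formed in the flask) | COCOc1cc(OC)cc(OC)c1C1=C(OC)C#CC=C1OC | intermediate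
19 | 6-[2,4-dimethoxy-6-(methoxymethoxy)phenyl]-5,7-dimethoxy-3-(4-methoxyphenyl)-4H-chromen-4-one | O=c1c(-c2ccc(OC)cc2)coc2cc(OC)c(-c3c(OC)cc(OC)cc3OCOC)c(OC)c12 | intermediate
20 | 6-(2-hydroxy-4,6-dimethoxyphenyl)-5,7-dimethoxy-3-(4-methoxyphenyl)-4H-chromen-4-one | O=c1c(-c2ccc(OC)cc2)coc2cc(OC)c(-c3c(OC)cc(OC)cc3O)c(OC)c12 | intermediate
21 | (4-methoxyphenyl)acetic acid | COc1ccc(CC(=O)O)cc1 | starting material
22 | 6-{2-hydroxy-4,6-dimethoxy-3-[(4-methoxyphenyl)acetyl]phenyl}-5,7-dimethoxy-3-(4-methoxyphenyl)-4H-chromen-4-one | O=c1c(-c2ccc(OC)cc2)coc2cc(OC)c(-c3c(OC)cc(OC)c(C(=O)Cc4ccc(OC)cc4)c3O)c(OC)c12 | intermediate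
23 | 6-{3-[3-(dimethylamino)-2-(4-methoxyphenyl)prop-2-enoyl]-2-hydroxy-4,6-dimethoxyphenyl}-5,7-dimethoxy-3-(4-methoxyphenyl)-4H-chromen-4-one (alkene geometry not fixed, formed in the flask) | O=c1c(-c2ccc(OC)cc2)coc2cc(OC)c(-c3c(OC)cc(OC)c(C(=O)C(=CN(C)C)c4ccc(OC)cc4)c3O)c(OC)c12 | intermediate
24 | 5,5',7,7'-tetramethoxy-3,3'-bis(4-methoxyphenyl)-4H,4'H-[6,8'-bichromene]-4,4'-dione (6,8''-bigenistein hexamethyl ether) | O=c1c(-c2ccc(OC)cc2)coc2cc(OC)c(-c3c(OC)cc(OC)c4c(=O)c(-c5ccc(OC)cc5)coc34)c(OC)c12 | intermediate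
25 | 5,5',7,7'-tetrahydroxy-3,3'-bis(4-hydroxyphenyl)-4H,4'H-[6,8'-bichromene]-4,4'-dione (6,8''-bigenistein) | O=c1c(-c2ccc(O)cc2)coc2cc(O)c(-c3c(O)cc(O)c4c(=O)c(-c5ccc(O)cc5)coc34)c(O)c12 | target

**Count and risks**
Total steps: 13. Longest linear sequence: 11 steps (steps 1, 2, 4, 5, 6, 7, 9, 10, 11, 12, 13).

Step 9 (proposed new method). What may go wrong: the ambident enolate may arylate at carbon and then pass its formyl group to the aryl anion. It may also arylate at oxygen from its extended form, so that the aryl anion cannot reach the ester and is protonated. The fallback uses known chemistry, sets out from 14 and returns at 19. Aryne 18 is released from 14 with CsF in THF at 125 °C (sealed tube) in the presence of acid 21. The carboxylate adds at C8a and the aryl anion at C4a takes over the acyl group (the known insertion of arynes into the C–O bond of carboxylic acids). This should give 1-[4-hydroxy-2,2',4',6-tetramethoxy-6'-(methoxymethoxy)biphenyl-3-yl]-2-(4-methoxyphenyl)ethan-1-one F1. Heating F1 with Me2NCH(OMe)2 in toluene at 100 °C gives 3-(dimethylamino)-1-[4-hydroxy-2,2',4',6-tetramethoxy-6'-(methoxymethoxy)biphenyl-3-yl]-2-(4-methoxyphenyl)prop-2-en-1-one F2 in the flask, which closes to 19 with loss of dimethylamine. The same two bonds to C8a and C4a are made on the aryne, with the same regiochemistry, but the ring closes in a second operation.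

Step 6. What may go wrong: loss of site selectivity, with bromination spilling onto ring B or occurring twice on ring A. The fallback avoids halogenation, sets out from 9 and returns at 14.
- Isopropyl isocyanate and Et3N in CH2Cl2 give 2,2',4',6-tetramethoxy-6'-(methoxymethoxy)biphenyl-4-yl propan-2-ylcarbamate F3.
- TBSOTf and TMEDA in Et2O silylate nitrogen in the flask to give 2,2',4',6-tetramethoxy-6'-(methoxymethoxy)biphenyl-4-yl [tert-butyl(dimethyl)silyl](propan-2-yl)carbamate F4.
- n-BuLi/TMEDA at −78 °C metalates the carbon between the carbamate and the methoxy group (directed ortho-metalation) to give {4-({[tert-butyl(dimethyl)silyl](propan-2-yl)carbamoyl}oxy)-2,2',4',6-tetramethoxy-6'-(methoxymethoxy)biphenyl-3-yl}lithium F5.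
- TMSCl converts F5 into 2,2',4',6-tetramethoxy-6'-(methoxymethoxy)-3-(trimethylsilyl)biphenyl-4-yl [tert-butyl(dimethyl)silyl](propan-2-yl)carbamate F6.
- Aqueous NaHSO4 work-up takes silicon off nitrogen and leaves 2,2',4',6-tetramethoxy-6'-(methoxymethoxy)-3-(trimethylsilyl)biphenyl-4-yl propan-2-ylcarbamate F7.
- DBU and Et2NH in MeCN at 40 °C cleave the carbamate to 2,2',4',6-tetramethoxy-6'-(methoxymethoxy)-3-(trimethylsilyl)biphenyl-4-ol F8.
- Tf2O and pyridine in CH2Cl2 at 0 °C give 14.

Step 11. What may go wrong: acyl transfer to a wrong carbon (para to the hydroxyl or C8 of unit 1), or consumption of the enolisable, electron-rich arylacetyl electrophile by self-condensation before it reaches the hindered ortho position. The fallback brings in only a small acetyl group and attaches the aryl ring last; it sets out from 20 and returns at 24.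
- Acetic acid in BF3·OEt2 at 80 °C gives 6-(3-acetyl-2-hydroxy-4,6-dimethoxyphenyl)-5,7-dimethoxy-3-(4-methoxyphenyl)-4H-chromen-4-one F9.
- Me2NCH(OMe)2 at 90 °C gives 6-{3-[(2E)-3-(dimethylamino)prop-2-enoyl]-2-hydroxy-4,6-dimethoxyphenyl}-5,7-dimethoxy-3-(4-methoxyphenyl)-4H-chromen-4-one F10.
- I2 and pyridine in CHCl3 at rt close the ring with iodination to 8-[5,7-dimethoxy-3-(4-methoxyphenyl)-4-oxo-4H-chromen-6-yl]-3-iodo-5,7-dimethoxy-4H-chromen-4-one F11.
- Suzuki–Miyaura coupling with (4-methoxyphenyl)boronic acid (Pd(PPh3)4, Na2CO3, DME/water, 80 °C) gives 24.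

Further compounds
F1 | step 9 | 1-[4-hydroxy-2,2',4',6-tetramethoxy-6'-(methoxymethoxy)biphenyl-3-yl]-2-(4-methoxyphenyl)ethan-1-one | COCOc1cc(OC)cc(OC)c1-c1c(OC)cc(O)c(C(=O)Cc2ccc(OC)cc2)c1OC
F2 | step 9 | 3-(dimethylamino)-1-[4-hydroxy-2,2',4',6-tetramethoxy-6'-(methoxymethoxy)biphenyl-3-yl]-2-(4-methoxyphenyl)prop-2-en-1-one | COCOc1cc(OC)cc(OC)c1-c1c(OC)cc(O)c(C(=O)C(=CN(C)C)c2ccc(OC)cc2)c1OC
F3 | step 6 | 2,2',4',6-tetramethoxy-6'-(methoxymethoxy)biphenyl-4-yl propan-2-ylcarbamate | COCOc1cc(OC)cc(OC)c1-c1c(OC)cc(OC(=O)NC(C)C)cc1OC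
F4 | step 6 | 2,2',4',6-tetramethoxy-6'-(methoxymethoxy)biphenyl-4-yl [tert-butyl(dimethyl)silyl](propan-2-yl)carbamate | COCOc1cc(OC)cc(OC)c1-c1c(OC)cc(OC(=O)N(C(C)C)[Si](C)(C)C(C)(C)C)cc1OC
F5 | step 6 | {4-({[tert-butyl(dimethyl)silyl](propan-2-yl)carbamoyl}oxy)-2,2',4',6-tetramethoxy-6'-(methoxymethoxy)biphenyl-3-yl}lithium | COCOc1cc(OC)cc(OC)c1-c1c(OC)cc(OC(=O)N(C(C)C)[Si](C)(C)C(C)(C)C)c([Li])c1OC
F6 | step 6 | 2,2',4',6-tetramethoxy-6'-(methoxymethoxy)-3-(trimethylsilyl)biphenyl-4-yl [tert-butyl(dimethyl)silyl](propan-2-yl)carbamate | COCOc1cc(OC)cc(OC)c1-c1c(OC)cc(OC(=O)N(C(C)C)[Si](C)(C)C(C)(C)C)c([Si](C)(C)C)c1OC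
F7 | step 6 | 2,2',4',6-tetramethoxy-6'-(methoxymethoxy)-3-(trimethylsilyl)biphenyl-4-yl propan-2-ylcarbamate | COCOc1cc(OC)cc(OC)c1-c1c(OC)cc(OC(=O)NC(C)C)c([Si](C)(C)C)c1OC
F8 | step 6 | 2,2',4',6-tetramethoxy-6'-(methoxymethoxy)-3-(trimethylsilyl)biphenyl-4-ol | COCOc1cc(OC)cc(OC)c1-c1c(OC)cc(O)c([Si](C)(C)C)c1OC
F9 | step 11 | 6-(3-acetyl-2-hydroxy-4,6-dimethoxyphenyl)-5,7-dimethoxy-3-(4-methoxyphenyl)-4H-chromen-4-one | O=c1c(-c2ccc(OC)cc2)coc2cc(OC)c(-c3c(OC)cc(OC)c(C(C)=O)c3O)c(OC)c12
F10 | step 11 | 6-{3-[(2E)-3-(dimethylamino)prop-2-enoyl]-2-hydroxy-4,6-dimethoxyphenyl}-5,7-dimethoxy-3-(4-methoxyphenyl)-4H-chromen-4-one | O=c1c(-c2ccc(OC)cc2)coc2cc(OC)c(-c3c(OC)cc(OC)c(C(=O)/C=C/N(C)C)c3O)c(OC)c12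
F11 | step 11 | 8-[5,7-dimethoxy-3-(4-methoxyphenyl)-4-oxo-4H-chromen-6-yl]-3-iodo-5,7-dimethoxy-4H-chromen-4-one | O=c1c(-c2ccc(OC)cc2)coc2cc(OC)c(-c3c(OC)cc(OC)c4c(=O)c(I)coc34)c(OC)c12
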